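**Retrosynthetic overview**
1. The oxolane and the δ-lactone (acylal) are closed last and together: periodate cleavage of the α-ketol in cyclopentanone template 22 frees an aldehyde and an acid that fold onto the glycolate hydroxyl (22 → 25).
2. The quaternary-carbon–CH bond comes from a photoredox Giese coupling of the tertiary hydroazulenyl radical (from oxalate 11) with chloro enone 19.
3. 19 comes from the (1R,5S) Grieco lactone 12: convex-face enolate hydroxylation, lactone opening, allylic oxidation, α-chlorination.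
4. 11 comes from 4,4-dimethylcyclohexenone 1: asymmetric conjugate addition, aldol cyclopentannulation, one-carbon ring expansion, methylenation.
5. Ring order: cyclopentane (step 2), cycloheptane (step 3), then oxolane and lactone in one operation (step 12).

Assumption: the carbinol epimer drawn for 7–11 is the expected aldol product; either epimer serves, because this carbon becomes the radical centre. Both antipodes of the Grieco lactone are taken as purchasable.

**Step 1**
Reactants: 1 4,4-dimethylcyclohex-2-en-1-one; 2 2-(2-bromoethyl)-2-methyl-1,3-dioxolane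
Product: 5 (3R)-3-[2-(2-methyl-1,3-dioxolan-2-yl)ethyl]-4,4-dimethylcyclohexan-1-one, via Grignard reagent 3 (not isolated), via diorganozinc 4 (not isolated)
Conditions: 2, Mg, THF; ZnCl2 (0.5 equiv), 1,4-dioxane, filter; then 1, Cu(OTf)2 (2 mol %), (S,R,R)-BINOL/bis(1-phenylethyl)amine phosphoramidite (4 mol %), toluene, −30 °C; aq. NH4Cl
Reagents that add atoms: none
Why: Copper-catalysed asymmetric conjugate addition of a functionalised dialkylzinc (Feringa type) to a gem-dimethyl enone; the ligand sets the centre next to CMe2 (the face that gives (S)-3-ethylcyclohexanone from cyclohexenone, here the R descriptor; the mirror-image ligand would give the antipode).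

**Step 2**
Reactants: 5 (3R)-3-[2-(2-methyl-1,3-dioxolan-2-yl)ethyl]-4,4-dimethylcyclohexan-1-one
Product: 7 (3S,3aR,7aR)-3-hydroxy-3,7,7-trimethyloctahydro-4H-inden-4-one (cis-fused), via diketone 6 (not isolated)
Conditions: 2 M HCl, THF, 23 °C; then KOH (0.2 equiv), MeOH, 0 °C
Reagents that add atoms: water O
Why: Ketal hydrolysis, then intramolecular aldol addition of the ring-ketone enolate onto the methyl ketone (5-membered closure); the cis ring fusion follows from the tether and from equilibration next to the ketone.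

**Step 3**
Reactants: 7 (3S,3aR,7aR)-3-hydroxy-3,7,7-trimethyloctahydro-4H-inden-4-one
Product: 9 (3S,3aR,8aR)-3-hydroxy-3,8,8-trimethyloctahydroazulen-4(1H)-one, via silyl ketone 8 (not isolated)
Conditions: Me3SiCHN2, AlMe3 (2.2 equiv), CH2Cl2, −78 → −20 °C; then 1 M HCl, THF
Reagents that add atoms: trimethylsilyldiazomethane C[Si](C)(C)C=[N+]=[N-]
Why: Lewis-acid-promoted diazoalkane ring expansion (Tiffeneau–Demjanov type); the less substituted α-methylene migrates, so the new CH2 enters away from the ring fusion and no stereocentre is touched.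

**Step 4**
Reactants: 9 (3S,3aR,8aR)-3-hydroxy-3,8,8-trimethyloctahydroazulen-4(1H)-one
Product: 10 (1S,3aR,8aS)-1,4,4-trimethyl-8-methylidenedecahydroazulen-1-ol
Conditions: Zn, CH2Br2, TiCl4, THF/CH2Cl2, 0 → 23 °C
Reagents that add atoms: dibromomethane BrCBr
Why: Takai–Lombardo methylenation is non-basic, so the β-hydroxy ketone neither retro-aldolises nor epimerises; the ring-fusion centre is locked once the ketone is gone.

**Step 5**
Reactants: 10 (1S,3aR,8aS)-1,4,4-trimethyl-8-methylidenedecahydroazulen-1-ol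
Product: 11 (1S,3aR,8aS)-1,4,4-trimethyl-8-methylidenedecahydroazulen-1-yl 1,3-dioxoisoindolin-2-yl oxalate
Conditions: (COCl)2, N-hydroxyphthalimide, THF, 0 °C; then 10, Et3N, DMAP (cat.), THF, 23 °C; used crude
Reagents that add atoms: oxalyl chloride O=C(Cl)C(Cl)=O; N-hydroxyphthalimide O=C1c2ccccc2C(=O)N1O
Why: Acylation of the tertiary alcohol gives an N-phthalimidoyl oxalate (Overman-type redox-active ester) for radical generation.

**Step 6**
Reactants: 12 (1R,5S)-2-oxabicyclo[3.3.0]oct-6-en-3-one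
Product: 14 (1R,4R,5S)-4-(triethylsilyloxy)-2-oxabicyclo[3.3.0]oct-6-en-3-one, via hydroxy lactone 13 (not isolated)
Conditions: KHMDS, THF, −78 °C; 2-(phenylsulfonyl)-3-phenyloxaziridine; then Et3SiCl, −78 → 0 °C
Reagents that add atoms: 2-(phenylsulfonyl)-3-phenyloxaziridine O=S(=O)(c1ccccc1)N1OC1c1ccccc1; chlorotriethylsilane CC[Si](Cl)(CC)CC
Why: Davis enolate hydroxylation on the convex face of the cis-fused bicycle sets the carbinol centre (R) that will carry the oxolane oxygen; the alkoxide is silylated in the flask.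

**Step 7**
Reactants: 14 (1R,4R,5S)-4-(triethylsilyloxy)-2-oxabicyclo[3.3.0]oct-6-en-3-one
Product: 17 methyl (2R)-2-[(1S,5R)-5-acetoxycyclopent-2-en-1-yl]-2-(triethylsilyloxy)acetate, via potassium carboxylate 15 (not isolated), via hydroxy ester 16 (not isolated)
Conditions: KOH (1.05 equiv), MeOH/H2O, 0 °C, evaporate; MeI, DMF; then Ac2O, pyridine, DMAP (cat.), 0 °C
Reagents that add atoms: potassium hydroxide [K+].[OH-]; iodomethane CI; acetic anhydride CC(=O)OC(C)=O
Why: Saponification, carboxylate alkylation and immediate acetylation (before relactonisation) open the template; no stereocentre is touched and the three oxygens are now differentiated.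

**Step 8**
Reactants: 17 methyl (2R)-2-[(1S,5R)-5-acetoxycyclopent-2-en-1-yl]-2-(triethylsilyloxy)acetate
Product: 18 methyl (2R)-2-[(1S,5S)-5-acetoxy-4-oxocyclopent-2-en-1-yl]-2-(triethylsilyloxy)acetate
Conditions: Rh2(cap)4 (1 mol %), t-BuOOH (70 % aq., 5 equiv), CH2Cl2, 40 °C
Reagents that add atoms: tert-butyl hydroperoxide CC(C)(C)OO
Why: Dirhodium caprolactamate/t-BuOOH allylic oxidation at the only allylic methylene (the other allylic site is a hindered, electron-poor methine) gives the enone.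

**Step 9**
Reactants: 18 methyl (2R)-2-[(1S,5S)-5-acetoxy-4-oxocyclopent-2-en-1-yl]-2-(triethylsilyloxy)acetate
Product: 19 methyl (2R)-2-[(1S,5S)-5-acetoxy-3-chloro-4-oxocyclopent-2-en-1-yl]-2-(triethylsilyloxy)acetate
Conditions: PhICl2, pyridine, CH2Cl2, 0 °C
Reagents that add atoms: iodobenzene dichloride ClI(Cl)c1ccccc1
Why: α-Chlorination of the enone (addition–elimination) marks the future aldehyde carbon and raises acceptor reactivity, as in α-chlorobutenolide acceptors.

**Step 10**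
Reactants: 11 N-phthalimidoyl oxalate of the hydroazulenol; 19 methyl (2R)-2-[(1S,5S)-5-acetoxy-3-chloro-4-oxocyclopent-2-en-1-yl]-2-(triethylsilyloxy)acetate
Product: 20 methyl (2R)-2-[(1S,2R,3S,5S)-5-acetoxy-3-chloro-4-oxo-2-[(1R,3aR,8aS)-1,4,4-trimethyl-8-methylidenedecahydroazulen-1-yl]cyclopentyl]-2-(triethylsilyloxy)acetate
Conditions: Ru(bpy)3(PF6)2 (1 mol %), Hantzsch ester (1.5 equiv), i-Pr2NEt·HBF4, CH2Cl2/THF, blue LEDs, 23 °C
Reagents that add atoms: none
Why: Photoredox Giese coupling: the tertiary radical attacks the enone β-carbon anti to the two cis substituents of the cyclopentenone, and reacts through its own convex face (cis to the ring-fusion hydrogens), so the quaternary centre and the adjacent CH are set in one bond formation; the chlorine-bearing centre is set by hydrogen transfer anti to the new substituent and is erased in step 11.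

**Step 11**
Reactants: 20 chloro ketone from step 10
Product: 22 methyl (2R)-2-[(1S,2R,3R,5S)-5-acetoxy-3-hydroxy-4-oxo-2-[(1R,3aR,8aS)-1,4,4-trimethyl-8-methylidenedecahydroazulen-1-yl]cyclopentyl]-2-(triethylsilyloxy)acetate, via silyl enol ether 21 (not isolated)
Conditions: Zn, Me3SiCl, TMEDA, Et2O, 23 °C; filter; then dimethyldioxirane, acetone/CH2Cl2, −78 °C; aq. citric acid
Reagents that add atoms: dimethyldioxirane CC1(C)OO1
Why: Zinc reduction of the α-chloro ketone gives the regiospecific silyl enol ether, and Rubottom oxidation follows because the electron-rich enol ether reacts far faster with the dioxirane than the 1,1-disubstituted alkene; the new carbinol configuration is irrelevant.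

**Step 12**
Reactants: 22 α-ketol from step 11
Product: 25 methyl (1S,4S,5R,6R,8R)-4-acetoxy-3-oxo-8-[(1R,3aR,8aS)-1,4,4-trimethyl-8-methylidenedecahydroazulen-1-yl]-2,7-dioxabicyclo[3.2.1]octane-6-carboxylate (CNP0215240.1), via aldehyde acid 23 (not isolated), via lactol acid 24 (not isolated)
Conditions: H5IO6, THF/H2O (4:1), 0 → 23 °C; extract; then PPTS (0.2 equiv), 4 Å MS, CH2Cl2, 23 °C
Reagents that add atoms: water O
Why: Key step: periodate (Malaprade-type) cleavage of the α-ketol cuts the template ring into carboxylic acid and aldehyde while the acid removes the silyl group; the freed hydroxyl adds to the aldehyde (lactol, oxolane ring) and the acid captures the lactol oxocarbenium ion (acylal, δ-lactone ring). The acetal centre is fixed by the bicyclic geometry and the other centres are carried unchanged.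

**Compound list**
1 | 4,4-dimethylcyclohex-2-en-1-one | CC1(C)CCC(=O)C=C1 | starting material
2 | 2-(2-bromoethyl)-2-methyl-1,3-dioxolane | CC1(CCBr)OCCO1 | starting material
3 | [2-(2-methyl-1,3-dioxolan-2-yl)ethyl]magnesium bromide | CC1(CC[Mg]Br)OCCO1 | intermediate (not isolated)
4 | bis[2-(2-methyl-1,3-dioxolan-2-yl)ethyl]zinc | CC1(CC[Zn]CCC2(C)OCCO2)OCCO1 | intermediate (not isolated)
5 | (3R)-3-[2-(2-methyl-1,3-dioxolan-2-yl)ethyl]-4,4-dimethylcyclohexan-1-one | O=C1CCC(C)(C)[C@H](CCC2(C)OCCO2)C1 | intermediate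
6 | (3R)-4,4-dimethyl-3-(3-oxobutyl)cyclohexan-1-one | O=C1CCC(C)(C)[C@H](CCC(C)=O)C1 | intermediate (not isolated)
7 | (3S,3aR,7aR)-3-hydroxy-3,7,7-trimethyloctahydro-4H-inden-4-one | O=C1CCC(C)(C)[C@@H]2CC[C@@](O)(C)[C@H]12 | intermediate
8 | (3S,3aR,8aR)-3-hydroxy-3,8,8-trimethyl-5-(trimethylsilyl)octahydroazulen-4(1H)-one, both C5 epimers | O=C1C([Si](C)(C)C)CCC(C)(C)[C@@H]2CC[C@@](O)(C)[C@H]12 | intermediate (not isolated)
9 | (3S,3aR,8aR)-3-hydroxy-3,8,8-trimethyloctahydroazulen-4(1H)-one | O=C1CCCC(C)(C)[C@@H]2CC[C@@](O)(C)[C@H]12 | intermediate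
10 | (1S,3aR,8aS)-1,4,4-trimethyl-8-methylidenedecahydroazulen-1-ol | C=C1CCCC(C)(C)[C@@H]2CC[C@@](O)(C)[C@H]12 | intermediate
11 | (1S,3aR,8aS)-1,4,4-trimethyl-8-methylidenedecahydroazulen-1-yl 1,3-dioxoisoindolin-2-yl oxalate | C=C1CCCC(C)(C)[C@@H]2CC[C@@](OC(=O)C(=O)ON3C(=O)c4ccccc4C3=O)(C)[C@H]12 | intermediate
12 | (1R,5S)-2-oxabicyclo[3.3.0]oct-6-en-3-one (Grieco lactone) | O=C1C[C@H]2C=CC[C@H]2O1 | starting material
13 | (1R,4R,5R)-4-hydroxy-2-oxabicyclo[3.3.0]oct-6-en-3-one (hydroxyl on the convex face) | O=C1[C@H](O)[C@H]2C=CC[C@H]2O1 | intermediate (not isolated)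
14 | (1R,4R,5S)-4-(triethylsilyloxy)-2-oxabicyclo[3.3.0]oct-6-en-3-one | O=C1[C@H](O[Si](CC)(CC)CC)[C@H]2C=CC[C@H]2O1 | intermediate
15 | potassium (2R)-2-[(1S,5R)-5-hydroxycyclopent-2-en-1-yl]-2-(triethylsilyloxy)acetate | [K+].[O-]C(=O)[C@H](O[Si](CC)(CC)CC)[C@H]1C=CC[C@H]1O | intermediate (not isolated)
16 | methyl (2R)-2-[(1S,5R)-5-hydroxycyclopent-2-en-1-yl]-2-(triethylsilyloxy)acetate | COC(=O)[C@H](O[Si](CC)(CC)CC)[C@H]1C=CC[C@H]1O | intermediate (not isolated)
17 | methyl (2R)-2-[(1S,5R)-5-acetoxycyclopent-2-en-1-yl]-2-(triethylsilyloxy)acetate | COC(=O)[C@H](O[Si](CC)(CC)CC)[C@H]1C=CC[C@H]1OC(C)=O | intermediate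
18 | methyl (2R)-2-[(1S,5S)-5-acetoxy-4-oxocyclopent-2-en-1-yl]-2-(triethylsilyloxy)acetate | COC(=O)[C@H](O[Si](CC)(CC)CC)[C@H]1C=CC(=O)[C@H]1OC(C)=O | intermediate
19 | methyl (2R)-2-[(1S,5S)-5-acetoxy-3-chloro-4-oxocyclopent-2-en-1-yl]-2-(triethylsilyloxy)acetate | COC(=O)[C@H](O[Si](CC)(CC)CC)[C@H]1C=C(Cl)C(=O)[C@H]1OC(C)=O | intermediate
20 | methyl (2R)-2-[(1S,2R,3S,5S)-5-acetoxy-3-chloro-4-oxo-2-[(1R,3aR,8aS)-1,4,4-trimethyl-8-methylidenedecahydroazulen-1-yl]cyclopentyl]-2-(triethylsilyloxy)acetate | C=C1CCCC(C)(C)[C@@H]2CC[C@@](C)([C@@H]3[C@H](Cl)C(=O)[C@@H](OC(C)=O)[C@H]3[C@@H](O[Si](CC)(CC)CC)C(=O)OC)[C@H]12 | intermediate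
21 | methyl (2R)-2-[(1S,2S,5S)-5-acetoxy-4-(trimethylsilyloxy)-2-[(1S,3aR,8aS)-1,4,4-trimethyl-8-methylidenedecahydroazulen-1-yl]cyclopent-3-en-1-yl]-2-(triethylsilyloxy)acetate (same spatial arrangement as in 20; two descriptors change with the substituent priorities) | C=C1CCCC(C)(C)[C@@H]2CC[C@@](C)([C@@H]3C=C(O[Si](C)(C)C)[C@@H](OC(C)=O)[C@H]3[C@@H](O[Si](CC)(CC)CC)C(=O)OC)[C@H]12 | intermediate (not isolated)
22 | methyl (2R)-2-[(1S,2R,3R,5S)-5-acetoxy-3-hydroxy-4-oxo-2-[(1R,3aR,8aS)-1,4,4-trimethyl-8-methylidenedecahydroazulen-1-yl]cyclopentyl]-2-(triethylsilyloxy)acetate | C=C1CCCC(C)(C)[C@@H]2CC[C@@](C)([C@@H]3[C@@H](O)C(=O)[C@@H](OC(C)=O)[C@H]3[C@@H](O[Si](CC)(CC)CC)C(=O)OC)[C@H]12 | intermediate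
23 | (2S,3S,4R)-2-acetoxy-3-[(1R)-2-methoxy-2-oxo-1-(triethylsilyloxy)ethyl]-5-oxo-4-[(1R,3aR,8aS)-1,4,4-trimethyl-8-methylidenedecahydroazulen-1-yl]pentanoic acid | C=C1CCCC(C)(C)[C@@H]2CC[C@@](C)([C@H](C=O)[C@@H]([C@H](OC(C)=O)C(=O)O)[C@@H](O[Si](CC)(CC)CC)C(=O)OC)[C@H]12 | intermediate (not isolated)
24 | (2S)-2-acetoxy-2-[(2R,3R,4R)-5-hydroxy-2-(methoxycarbonyl)-4-[(1R,3aR,8aS)-1,4,4-trimethyl-8-methylidenedecahydroazulen-1-yl]oxolan-3-yl]acetic acid, both lactol anomers | C=C1CCCC(C)(C)[C@@H]2CC[C@@](C)([C@@H]3C(O)O[C@@H](C(=O)OC)[C@@H]3[C@H](OC(C)=O)C(=O)O)[C@H]12 | intermediate (not isolated)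
25 | methyl (1S,4S,5R,6R,8R)-4-acetoxy-3-oxo-8-[(1R,3aR,8aS)-1,4,4-trimethyl-8-methylidenedecahydroazulen-1-yl]-2,7-dioxabicyclo[3.2.1]octane-6-carboxylate | C=C1CCCC(C)(C)[C@@H]2CC[C@@](C)([C@@H]3[C@@H]4OC(=O)[C@@H](OC(C)=O)[C@H]3[C@H](C(=O)OC)O4)[C@H]12 | target

**Step count and risks**
Total steps: 12
Longest linear sequence: 8 steps
The longest chain is the hydroazulene branch followed by the coupling and the two steps after it; the acceptor branch is one step shorter.

The three steps most likely to fail: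

Step 10 (hindered radical coupling; the chloro enone may be reduced by the photocatalyst system). Fallback: set out from 10 and acylate it with MeO2CCOCl (Et3N, DMAP, CH2Cl2) to the methyl oxalate F1, then saponify with CsOH (1 equiv, THF/H2O) to the caesium oxalate F2. Couple F2 redox-neutrally (Ir[dF(CF3)ppy]2(dtbbpy)PF6, DME/DMF/H2O, blue LEDs) with the chlorine-free enone 18 to give the ketone F3. Kinetic enolisation of F3 at the methylene (LiHMDS added to F3 premixed with Me3SiCl, THF, −78 °C) comes back to the route at silyl enol ether 21.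

Step 11 (zinc must spare the neighbouring α-acetoxy ketone, and the dioxirane must spare the exocyclic alkene). Fallback: set out from 20 and remove the silyl group with HF·pyridine to give the chloro alcohol F4. The glycolate hydroxyl then displaces the α-keto chloride, which stands trans to it (K2CO3, MeCN), giving the 2-oxabicyclo[2.2.1]heptan-6-one F5. Baeyer–Villiger oxidation with Me3SiOOSiMe3 and catalytic Me3SiOTf (the bridgehead α-alkoxy carbon migrates, the alkene is untouched) comes back to the route at 25.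

Step 12 (two ring closures after the cleavage; the freed hydroxyl could instead lactonise onto the acid). Fallback: set out from 22 and cleave with NaIO4 in buffered THF/H2O so that the silyl ether stays; aldehyde acid 23 then closes to its ring tautomer, the hydroxy δ-lactone F6, which is isolated. Acetylation (Ac2O, pyridine) gives the acetoxy δ-lactone F7, so the six-membered ring is fixed first. HF·pyridine frees the glycolate hydroxyl to give the hydroxy diacetate F8, and BF3·OEt2 at −40 °C lets this hydroxyl displace the anomeric acetate, which comes back to the route at 25.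

**Further compounds**
F1 | step 10 | (1S,3aR,8aS)-1,4,4-trimethyl-8-methylidenedecahydroazulen-1-yl methyl oxalate | C=C1CCCC(C)(C)[C@@H]2CC[C@@](OC(=O)C(=O)OC)(C)[C@H]12
F2 | step 10 | caesium (1S,3aR,8aS)-1,4,4-trimethyl-8-methylidenedecahydroazulen-1-yl oxalate | C=C1CCCC(C)(C)[C@@H]2CC[C@@](OC(=O)C(=O)[O-])(C)[C@H]12.[Cs+]
F3 | step 10 | methyl (2R)-2-[(1S,2R,5S)-5-acetoxy-4-oxo-2-[(1S,3aR,8aS)-1,4,4-trimethyl-8-methylidenedecahydroazulen-1-yl]cyclopentyl]-2-(triethylsilyloxy)acetate (same spatial arrangement as in 20) | C=C1CCCC(C)(C)[C@@H]2CC[C@@](C)([C@@H]3CC(=O)[C@@H](OC(C)=O)[C@H]3[C@@H](O[Si](CC)(CC)CC)C(=O)OC)[C@H]12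
F4 | step 11 | methyl (2R)-2-[(1R,2R,3S,5S)-5-acetoxy-3-chloro-4-oxo-2-[(1R,3aR,8aS)-1,4,4-trimethyl-8-methylidenedecahydroazulen-1-yl]cyclopentyl]-2-hydroxyacetate | C=C1CCCC(C)(C)[C@@H]2CC[C@@](C)([C@@H]3[C@H](Cl)C(=O)[C@@H](OC(C)=O)[C@H]3[C@@H](O)C(=O)OC)[C@H]12
F5 | step 11 | methyl 5-acetoxy-6-oxo-7-[(1R,3aR,8aS)-1,4,4-trimethyl-8-methylidenedecahydroazulen-1-yl]-2-oxabicyclo[2.2.1]heptane-3-carboxylate, all centres as in 25 | C=C1CCCC(C)(C)[C@@H]2CC[C@@](C)([C@@H]3[C@@H]4C(=O)[C@@H](OC(C)=O)[C@H]3[C@H](C(=O)OC)O4)[C@H]12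
F6 | step 12 | methyl (2R)-2-[3-acetoxy-6-hydroxy-2-oxo-5-[(1R,3aR,8aS)-1,4,4-trimethyl-8-methylidenedecahydroazulen-1-yl]oxan-4-yl]-2-(triethylsilyloxy)acetate, ring centres as in 23, both anomers | C=C1CCCC(C)(C)[C@@H]2CC[C@@](C)([C@@H]3C(O)OC(=O)[C@@H](OC(C)=O)[C@H]3[C@@H](O[Si](CC)(CC)CC)C(=O)OC)[C@H]12
F7 | step 12 | methyl (2R)-2-[3,6-diacetoxy-2-oxo-5-[(1R,3aR,8aS)-1,4,4-trimethyl-8-methylidenedecahydroazulen-1-yl]oxan-4-yl]-2-(triethylsilyloxy)acetate, ring centres as in 23, both anomers | C=C1CCCC(C)(C)[C@@H]2CC[C@@](C)([C@@H]3C(OC(C)=O)OC(=O)[C@@H](OC(C)=O)[C@H]3[C@@H](O[Si](CC)(CC)CC)C(=O)OC)[C@H]12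
F8 | step 12 | methyl (2R)-2-[3,6-diacetoxy-2-oxo-5-[(1R,3aR,8aS)-1,4,4-trimethyl-8-methylidenedecahydroazulen-1-yl]oxan-4-yl]-2-hydroxyacetate, ring centres as in 23, both anomers | C=C1CCCC(C)(C)[C@@H]2CC[C@@](C)([C@@H]3C(OC(C)=O)OC(=O)[C@@H](OC(C)=O)[C@H]3[C@@H](O)C(=O)OC)[C@H]12
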